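## Retrosynthetic overview
1. The target comes from a fully protected 3,5,7,8,5'-pentamethoxy-2',4'-bis(benzyloxy)flavone by chelation-controlled 5-O-demethylation, then hydrogenolysis of both benzyl ethers.
2. The 3-OMe group comes from O-methylation of a flavonol, which is made by C-3 oxidation (dioxirane epoxidation) of the corresponding flavone.
3. Ring C (the pyranone) is the only ring built. It is closed last, by oxidative cyclisation (O1–C2 bond) of a 2'-hydroxychalcone; rings A and B are bought as arenes.
4. Key C–C bond: Claisen–Schmidt crossed aldol condensation of 2-hydroxy-3,4,6-trimethoxyacetophenone with 2,4-bis(benzyloxy)-5-methoxybenzaldehyde.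
5. The ketone comes from 3,4,5-trimethoxyphenol (methylation, Friedel–Crafts acylation with ortho-demethylation). The aldehyde comes from isovanillin (benzylation, Baeyer–Villiger, benzylation, Vilsmeier–Haack).

Assumption: the target SMILES has no stereocentre, axis or stereogenic alkene, so the compound is achiral and no enantioselective step is needed; transient racemic centres are all destroyed on the way.

## Route

Step 1
Reactants: 1 3,4,5-trimethoxyphenol
Product: 2 1,2,3,5-tetramethoxybenzene
Conditions: MeI (1.5 equiv), K2CO3 (2 equiv), acetone, reflux, 8 h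
Reagents that add atoms: methyl iodide, CI
Why: Williamson ether synthesis (SN2 O-methylation of the only phenoxide) gives the symmetric tetramethyl ether cleanly.

Step 2
Reactants: 2 1,2,3,5-tetramethoxybenzene
Product: 4 2-hydroxy-3,4,6-trimethoxyacetophenone, via 2,3,4,6-tetramethoxyacetophenone 3 (not isolated)
Conditions: AcCl (1.2 equiv), AlCl3 (2.5 equiv), Et2O, 0 °C → reflux, 6 h; then ice/2 M HCl
Reagents that add atoms: acetyl chloride, CC(Cl)=O
Why: Friedel–Crafts acylation can only hit the two equivalent free positions, and AlCl3 chelated to the new ketone cleaves the crowded, out-of-plane 2-OMe (buttressed by 3-OMe) faster than the 6-OMe, giving the hydrogen-bonded o-hydroxyketone (checked by NOE from H-5 to both flanking OMe groups).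

Step 3
Reactants: 5 isovanillin (3-hydroxy-4-methoxybenzaldehyde)
Product: 6 3-(benzyloxy)-4-methoxybenzaldehyde
Conditions: BnBr (1.1 equiv), K2CO3 (1.5 equiv), DMF, 60 °C, 4 h
Reagents that add atoms: benzyl bromide, BrCc1ccccc1
Why: Williamson O-benzylation of the single phenol; the non-enolisable aldehyde is inert to carbonate.

Step 4
Reactants: 6 3-(benzyloxy)-4-methoxybenzaldehyde
Product: 8 3-(benzyloxy)-4-methoxyphenol, via 3-(benzyloxy)-4-methoxyphenyl formate 7 (not isolated)
Conditions: mCPBA (1.3 equiv), CH2Cl2, 0 °C → rt, 12 h; crude formate, K2CO3 (0.2 equiv), MeOH, rt, 1 h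
Reagents that add atoms: mCPBA, O=C(OO)c1cccc(Cl)c1
Why: Baeyer–Villiger (Dakin-type) oxidation, in which the electron-rich p-methoxyaryl group migrates in the Criegee intermediate, and the aryl formate is then removed by base-catalysed transesterification without touching the ethers.

Step 5
Reactants: 8 3-(benzyloxy)-4-methoxyphenol
Product: 9 2,4-bis(benzyloxy)-1-methoxybenzene
Conditions: BnBr (1.1 equiv), K2CO3 (1.5 equiv), DMF, 60 °C, 4 h
Reagents that add atoms: benzyl bromide, BrCc1ccccc1
Why: Williamson O-benzylation of the only free phenol.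

Step 6
Reactants: 9 2,4-bis(benzyloxy)-1-methoxybenzene
Product: 11 2,4-bis(benzyloxy)-5-methoxybenzaldehyde, via aryl iminium salt 10 (not isolated)
Conditions: POCl3 (2 equiv), DMF, 0 → 70 °C, 3 h; then ice–H2O, rt, 2 h
Reagents that add atoms: DMF, CN(C)C=O; water, O
Why: Vilsmeier–Haack formylation attacks C-5, the only position that is para to one benzyloxy group and ortho to the other (C-3 is shielded between two OBn groups), the same orientation as in 1,2,4-trimethoxybenzene.

Step 7
Reactants: 4 2-hydroxy-3,4,6-trimethoxyacetophenone; 11 2,4-bis(benzyloxy)-5-methoxybenzaldehyde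
Product: 13 (E)-2,4-bis(benzyloxy)-2'-hydroxy-3',4',5,6'-tetramethoxychalcone, via beta-hydroxyketone aldol adduct 12 (not isolated)
Conditions: KOH (50 % aq, 10 equiv), EtOH–THF, rt, 48 h; then 1 M HCl to pH 3
Reagents that add atoms: none
Why: Claisen–Schmidt crossed aldol condensation, where only the methyl ketone can enolise and only the aldehyde can accept, and E1cB dehydration of racemic 12 removes its carbinol centre and gives the thermodynamic E-enone.

Step 8
Reactants: 13 (E)-2,4-bis(benzyloxy)-2'-hydroxy-3',4',5,6'-tetramethoxychalcone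
Product: 15 2',4'-bis(benzyloxy)-5,7,8,5'-tetramethoxyflavone, via 3-iodoflavanone 14 (not isolated)
Conditions: I2 (0.1 equiv), DMSO, 125 °C, 2–3 h; aq Na2S2O3 wash
Reagents that add atoms: none
Why: In this iodine-catalysed oxidative cyclisation (I2/DMSO) the single free 2'-OH closes 6-endo onto the iodine-activated enone, loss of HI from 14 aromatises the pyranone, DMSO re-oxidises HI, and the 5,7,8-pattern follows unambiguously.

Step 9
Reactants: 15 2',4'-bis(benzyloxy)-5,7,8,5'-tetramethoxyflavone
Product: 17 2',4'-bis(benzyloxy)-3-hydroxy-5,7,8,5'-tetramethoxyflavone, via flavone 2,3-epoxide 16 (not isolated)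
Conditions: DMDO (ca. 0.08 M in acetone, 3 equiv in portions), CH2Cl2, 0 °C → rt, 24 h; then p-TsOH·H2O (cat.), CH2Cl2, rt, 1 h
Reagents that add atoms: dimethyldioxirane, CC1(C)OO1
Why: Dioxirane epoxidation of the enol-ether-like C2=C3 bond, then acid-catalysed epoxide opening and tautomerisation, gives the flavonol and avoids the aurone formation that troubles Algar–Flynn–Oyamada oxidation of 6'-alkoxychalcones.

Step 10
Reactants: 17 2',4'-bis(benzyloxy)-3-hydroxy-5,7,8,5'-tetramethoxyflavone
Product: 18 2',4'-bis(benzyloxy)-3,5,7,8,5'-pentamethoxyflavone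
Conditions: MeI (2 equiv), K2CO3 (3 equiv), DMF, rt, 12 h
Reagents that add atoms: methyl iodide, CI
Why: Williamson O-methylation of the only free, acidic enolic 3-OH.

Step 11
Reactants: 18 2',4'-bis(benzyloxy)-3,5,7,8,5'-pentamethoxyflavone
Product: 19 2',4'-bis(benzyloxy)-5-hydroxy-3,7,8,5'-tetramethoxyflavone
Conditions: AlCl3 (5 % w/v in MeCN, ca. 5 equiv), 50–60 °C, 1–2 h (HPLC control); then 2 % aq HCl, 60 °C, 20 min
Reagents that add atoms: none
Why: In this chelation-controlled Lewis-acid ether cleavage the six-membered Al chelate between C4=O and the peri 5-OMe makes that methyl the fastest to leave in MeCN-attenuated AlCl3, ahead of 3-OMe and the unchelated ethers, and any partly debenzylated material still converges on the target in the last step.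

Step 12
Reactants: 19 2',4'-bis(benzyloxy)-5-hydroxy-3,7,8,5'-tetramethoxyflavone
Product: 20 5,2',4'-trihydroxy-3,7,8,5'-tetramethoxyflavone
Conditions: H2 (1 atm), 10 % Pd/C, EtOAc–MeOH, rt, 3 h; filter and concentrate under N2
Reagents that add atoms: none
Why: Catalytic hydrogenolysis removes both aryl benzyl ethers, while the tetrasubstituted vinylogous-ester C2=C3 bond and the methyl ethers are inert at 1 atm, giving the achiral target.

## Compound list
1 | 3,4,5-trimethoxyphenol | COc1cc(O)cc(OC)c1OC | starting material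
2 | 1,2,3,5-tetramethoxybenzene | COc1cc(OC)c(OC)c(OC)c1 | intermediate
3 | 2,3,4,6-tetramethoxyacetophenone (not isolated) | CC(=O)c1c(OC)cc(OC)c(OC)c1OC | intermediate
4 | 2-hydroxy-3,4,6-trimethoxyacetophenone | CC(=O)c1c(O)c(OC)c(OC)cc1OC | intermediate
5 | isovanillin (3-hydroxy-4-methoxybenzaldehyde) | COc1ccc(C=O)cc1O | starting material
6 | 3-(benzyloxy)-4-methoxybenzaldehyde | COc1ccc(C=O)cc1OCc1ccccc1 | intermediate
7 | 3-(benzyloxy)-4-methoxyphenyl formate (not isolated) | COc1ccc(OC=O)cc1OCc1ccccc1 | intermediate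
8 | 3-(benzyloxy)-4-methoxyphenol | COc1ccc(O)cc1OCc1ccccc1 | intermediate
9 | 2,4-bis(benzyloxy)-1-methoxybenzene | COc1ccc(OCc2ccccc2)cc1OCc1ccccc1 | intermediate
10 | [2,4-bis(benzyloxy)-5-methoxybenzylidene]dimethyliminium dichlorophosphate (not isolated) | COc1cc(C=[N+](C)C)c(OCc2ccccc2)cc1OCc1ccccc1.[O-]P(=O)(Cl)Cl | intermediate
11 | 2,4-bis(benzyloxy)-5-methoxybenzaldehyde | COc1cc(C=O)c(OCc2ccccc2)cc1OCc1ccccc1 | intermediate
12 | 3-[2,4-bis(benzyloxy)-5-methoxyphenyl]-3-hydroxy-1-(2-hydroxy-3,4,6-trimethoxyphenyl)propan-1-one (racemic, not isolated) | COc1cc(C(O)CC(=O)c2c(O)c(OC)c(OC)cc2OC)c(OCc2ccccc2)cc1OCc1ccccc1 | intermediate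
13 | (E)-3-[2,4-bis(benzyloxy)-5-methoxyphenyl]-1-(2-hydroxy-3,4,6-trimethoxyphenyl)prop-2-en-1-one (the chalcone) | COc1cc(/C=C/C(=O)c2c(O)c(OC)c(OC)cc2OC)c(OCc2ccccc2)cc1OCc1ccccc1 | intermediate
14 | 2-[2,4-bis(benzyloxy)-5-methoxyphenyl]-3-iodo-5,7,8-trimethoxychroman-4-one (racemic, not isolated) | COc1cc(C2Oc3c(OC)c(OC)cc(OC)c3C(=O)C2I)c(OCc2ccccc2)cc1OCc1ccccc1 | intermediate
15 | 2',4'-bis(benzyloxy)-5,7,8,5'-tetramethoxyflavone | COc1cc(-c2cc(=O)c3c(OC)cc(OC)c(OC)c3o2)c(OCc2ccccc2)cc1OCc1ccccc1 | intermediate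
16 | 2,3-epoxide of flavone 15 (racemic, not isolated) | COc1cc(C23OC2C(=O)c2c(OC)cc(OC)c(OC)c2O3)c(OCc2ccccc2)cc1OCc1ccccc1 | intermediate
17 | 2',4'-bis(benzyloxy)-3-hydroxy-5,7,8,5'-tetramethoxyflavone | COc1cc(-c2oc3c(OC)c(OC)cc(OC)c3c(=O)c2O)c(OCc2ccccc2)cc1OCc1ccccc1 | intermediate
18 | 2',4'-bis(benzyloxy)-3,5,7,8,5'-pentamethoxyflavone | COc1cc(-c2oc3c(OC)c(OC)cc(OC)c3c(=O)c2OC)c(OCc2ccccc2)cc1OCc1ccccc1 | intermediate
19 | 2',4'-bis(benzyloxy)-5-hydroxy-3,7,8,5'-tetramethoxyflavone | COc1cc(-c2oc3c(OC)c(OC)cc(O)c3c(=O)c2OC)c(OCc2ccccc2)cc1OCc1ccccc1 | intermediate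
20 | 5,2',4'-trihydroxy-3,7,8,5'-tetramethoxyflavone (achiral) | COc1cc(-c2oc3c(OC)c(OC)cc(O)c3c(=O)c2OC)c(O)cc1O | target

## Step count and risks
Total steps: 12. Longest linear sequence: 10 steps (5 → 20, steps 3–12). The ketone branch (steps 1–2) joins at step 7.

**Step 9 (C-3 oxidation) is the most likely to fail.** The 2'-substituted, twisted flavone may epoxidise slowly, and excess dioxirane could attack the very electron-rich B ring or the benzylic CH2 groups. The fallback replaces electrophilic oxidation with directed metalation. It sets out from flavone 15, which is deprotonated at C-3 with LDA (THF, −78 °C) in the presence of B(OMe)3. After an AcOH quench this gives dimethyl [2',4'-bis(benzyloxy)-5,7,8,5'-tetramethoxyflavon-3-yl]boronate F1. F1 is oxidised without purification with 30 % H2O2, and the route is rejoined at flavonol 17.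

**Step 11 (selective 5-O-demethylation) is second.** The 3-OMe is the next most labile ether, and partial benzyl loss makes the reaction hard to monitor. The fallback reverses the order of deprotection. It sets out from 18, which is hydrogenolysed first (H2, Pd/C, EtOAc–MeOH) to 2',4'-dihydroxy-3,5,7,8,5'-pentamethoxyflavone F2. With no benzyl ether left, the 5-OMe is then cleaved with the more reactive AlBr3 (5 % w/v in MeCN, 0 °C → rt, then dilute HCl). The lower temperature widens the rate gap between 5-OMe and 3-OMe. This bypasses 19 and rejoins at target 20.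

**Step 8 (I2/DMSO cyclisation) is third.** HI at 125 °C can erode the 5-OMe or the benzyl ethers, and the electron-rich rings can be iodinated. The fallback splits ring closure from dehydrogenation and uses no iodine. It sets out from chalcone 13, which is isomerised by oxa-Michael addition (NaOAc, EtOH, reflux) to racemic 2',4'-bis(benzyloxy)-5,7,8,5'-tetramethoxyflavanone F3. F3 is dehydrogenated with DDQ (dioxane, reflux), and the route is rejoined at flavone 15.

Further compounds
F1 | step 9 | dimethyl [2',4'-bis(benzyloxy)-5,7,8,5'-tetramethoxyflavon-3-yl]boronate | COc1cc(-c2oc3c(OC)c(OC)cc(OC)c3c(=O)c2B(OC)OC)c(OCc2ccccc2)cc1OCc1ccccc1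
F2 | step 11 | 2',4'-dihydroxy-3,5,7,8,5'-pentamethoxyflavone | COc1cc(-c2oc3c(OC)c(OC)cc(OC)c3c(=O)c2OC)c(O)cc1O
F3 | step 8 | 2',4'-bis(benzyloxy)-5,7,8,5'-tetramethoxyflavanone (racemic) | COc1cc(C2CC(=O)c3c(OC)cc(OC)c(OC)c3O2)c(OCc2ccccc2)cc1OCc1ccccc1
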